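**Time first.** In 80 s the enzyme passes through 5.36 of its mean lifetimes of 14.9 s, so this flask is a contest between a dying catalyst and a rate law that is slow at high load.

starting material 0.050 M; enzyme 0.30 µM; time 80 s

    enzyme → spent catalyst (k1 = 0.067 s⁻¹)
    crystals ⇌ product, rate k2*(cs2 - [product]) while solid is left; crystals form when [product] > cs2 (cs2 = 2.8 mM, k2 = 1.0 s⁻¹)
    starting material + enzyme → product + enzyme, rate k3*[starting material]*[enzyme]/(1 + ([starting material]/Km3) + ([starting material]/Ksi3)^2) (Km3 = 0.12 M, Ksi3 = 9.2 mM, k3 = 2.0 × 10⁶ L mol⁻¹ s⁻¹)

- Thursday's: doubling the solubility in step 2, all else as stated
- Friday's: doubling the dissolution coefficient of step 2, all else as stated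
- Monday's: doubling the amount of enzyme, all else as stated

- amounts and yields of product count crystals too
- given per volume of solution although it is solid: crystals
- run time (flask): 80 s

1. the product and crystals together standing at 80 s, as a percentage of the starting material charged
2. the change that raises the amount of product and crystals together at 80 s, in percent of the starting material charged most ("none" if none brings more than 2 percentage points) (Thursday's / Friday's / Monday's / none)
3. amount of product and crystals together at 80 s, in percent of the starting material charged, after Monday's

**First instants.** Write S for the concentration of starting material. The denominator of step 3 stands at 31.0, nearly all of it from the squared term (substrate inhibition). The flask therefore starts at 0.969 mM s⁻¹, and dissolved product reaches its solubility in about 2.89 s. Crystals then begin. Step 2 shifts product between two forms that are counted together, and product stands nowhere in the rate law of step 3, so crystals change the split and leave the total alone.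

**The middle.** As S falls in this flask, the denominator shrinks and each enzyme works faster, while the enzyme itself decays. Dividing the rate of step 3 by S and multiplying it by its denominator separates the two, and the enzyme's time integral then stands on one side, with S on the other.

**The end.** That integral times the rate constant of step 3 gives 8.91, the enzyme budget B. With c the charge, K the constant Km and J the constant Ksi, going from c down to S costs ln(c/S) + (c − S)/K + (c·c − S·S)/(2J·J). The squared term of the full charge alone costs 14.8, which is more than the budget, so this flask stops with starting material left, with 0.470% of the enzyme at 80 s.

**Going round.** By hand, the squared term alone gives S = 31.5 mM. Putting that into the other two terms gives 33.1 mM, and one more round gives 32.9 mM, so y is 34.1%. Monday's doubles the budget to 17.8, which exceeds that squared cost, and the surplus goes into the logarithm. Starting from S = 3.56 mM and going round once gives 3.21 mM, so yb is 93.6%. The best change is Monday's.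

**The forecast.** It gives 34.1%, Monday's and 93.5%, holding that “doubling the enzyme carries the reaction past the inhibited region”.

**The result.** The flask gives 34.1%, and Monday's is best, gaining 59 percentage points and reaching 93.5%, while Thursday's gains 0 points. An enzyme charge of 0.335 µM instead of 0.30 µM already moves y by 5 points. The neighbouring flask with 0.030 M of starting material has the same budget, 8.91, but its squared cost is 5.32, so the surplus leaves S at 1.06 mM, a reckoned 96.5%, and that flask stands at 96.5%.

The numbers of this flask are made up, and the outcome is calculated.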